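## Retrosynthetic overview (germacranolide numbering: ring C1–C10, lactone C11–C13, C14 on C10, C15 on C4)

1. The C8 ester is cut last: alcohol 17 plus (2R,3R)-epoxyangelic acid 21, whose oxirane comes from a Sharpless epoxidation in a separate branch.
2. The ten-membered carbocycle and the α-methylene-γ-lactone are cut together at C7–C8, C6–C7 and O6–C12. This gives acyclic epoxy dialdehyde 11 and the C4 linchpin 14, which acts as a C7 1,1-dinucleophile under chromium, so both rings form in one flask.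
3. Dialdehyde 11: the 1,10-oxirane by Shi epoxidation of the E-alkene; C3–C4 by asymmetric Ni/Cr alkenylation of aldehyde 6 with Z-iodide 3; the E-alkene by carboalumination of alkyne 4.
4. Ring order: side-chain oxirane (branch) → 1,10-oxirane (step 7) → carbocycle and lactone together (step 11) → final acylation.

Assumption: L1 (valinol-derived 2-(4-isopropyloxazolin-2-yl)anilide methanesulfonamide) and L2 (3,6-di-tert-butyl-1,8-bis(4-isopropyloxazolin-2-yl)carbazole) are each used as the enantiomer that gives the face selectivity stated in steps 5 and 11; I have not verified which enantiomer that is.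

## Route

Step 1
Reactants: 1 but-2-yn-1-ol
Product: 2 (Z)-3-iodobut-2-en-1-ol
Conditions: NaAlH2(OCH2CH2OMe)2 (Red-Al), THF, 0 °C to rt; then I2, −78 °C
Reagents that add atoms: iodine, II
Why: Hydroxyl-directed trans-hydroalumination puts aluminium on C3 cis to CH2O in a five-membered alkoxyalanate, and iodinolysis with retention gives the Z-iodide (hydroalumination–iodination).

Step 2
Reactants: 2 (Z)-3-iodobut-2-en-1-ol
Product: 3 (Z)-tert-butyl[(3-iodobut-2-en-1-yl)oxy]dimethylsilane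
Conditions: TBSCl, imidazole, CH2Cl2, 0 °C to rt
Reagents that add atoms: tert-butylchlorodimethylsilane, CC(C)(C)[Si](C)(C)Cl
Why: Silyl ether protection of the primary alcohol, so that later only the C3 hydroxyl is free for acylation.

Step 3
Reactants: 4 tert-butyl(but-3-yn-1-yloxy)dimethylsilane
Product: 5 (E)-6-[(tert-butyldimethylsilyl)oxy]-4-methylhex-3-en-1-ol
Conditions: Me3Al, Cp2ZrCl2 (20 mol %), CH2Cl2, 0 °C to rt; then n-BuLi, THF–hexane, −78 °C; ethylene oxide, −78 to 0 °C
Reagents that add atoms: trimethylaluminium, C[Al](C)C; ethylene oxide, C1CO1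
Why: Negishi zirconium-catalysed carboalumination adds methyl and aluminium syn, with methyl on the internal carbon, which fixes the E-trisubstituted alkene; the derived alanate opens ethylene oxide with retention.

Step 4
Reactants: 5 (E)-6-[(tert-butyldimethylsilyl)oxy]-4-methylhex-3-en-1-ol
Product: 6 (E)-6-[(tert-butyldimethylsilyl)oxy]-4-methylhex-3-enal
Conditions: Dess–Martin periodinane, CH2Cl2, 0 °C; used crude
Reagents that add atoms: none
Why: Dess–Martin oxidation is mild enough to give the β,γ-unsaturated aldehyde without moving the alkene into conjugation.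

Step 5
Reactants: 6 (E)-6-[(tert-butyldimethylsilyl)oxy]-4-methylhex-3-enal; 3 (Z)-tert-butyl[(3-iodobut-2-en-1-yl)oxy]dimethylsilane
Product: 7 (2Z,4S,6E)-1,9-bis[(tert-butyldimethylsilyl)oxy]-3,7-dimethylnona-2,6-dien-4-ol
Conditions: CrCl2 (10 mol %), L1 (11 mol %), Et3N (20 mol %), NiCl2·(2,9-dimethyl-1,10-phenanthroline) (2 mol %), Mn, Cp2ZrCl2, LiCl, MeCN, rt
Reagents that add atoms: none
Why: Catalytic asymmetric Nozaki–Hiyama–Kishi alkenylation: the alkenylchromium forms with retention of the Z geometry and adds to the Re face of the aldehyde under control of the chiral chromium sulfonamide complex (3S), and the non-basic medium leaves the skipped alkene in place.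

Step 6
Reactants: 7 (2Z,4S,6E)-1,9-bis[(tert-butyldimethylsilyl)oxy]-3,7-dimethylnona-2,6-dien-4-ol
Product: 8 (2Z,4S,6E)-1,9-bis[(tert-butyldimethylsilyl)oxy]-3,7-dimethylnona-2,6-dien-4-yl 2-methylpropanoate
Conditions: isobutyryl chloride, Et3N, DMAP (cat.), CH2Cl2, 0 °C
Reagents that add atoms: 2-methylpropanoyl chloride, CC(C)C(Cl)=O
Why: DMAP-catalysed acylation puts the C3 ester of the target on the only free hydroxyl.

Step 7
Reactants: 8 (2Z,4S,6E)-1,9-bis[(tert-butyldimethylsilyl)oxy]-3,7-dimethylnona-2,6-dien-4-yl 2-methylpropanoate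
Product: 9 (2Z,4S)-1-[(tert-butyldimethylsilyl)oxy]-5-[(2R,3R)-3-{2-[(tert-butyldimethylsilyl)oxy]ethyl}-3-methyloxiran-2-yl]-3-methylpent-2-en-4-yl 2-methylpropanoate
Conditions: D-fructose-derived Shi ketone (30 mol %), KHSO5 (Oxone), K2CO3, Bu4NHSO4 (cat.), MeCN–(MeO)2CH2–aq. buffer pH 10.5, 0 °C
Reagents that add atoms: potassium peroxymonosulfate, [K+].[O-]S(=O)(=O)OO
Why: Shi epoxidation: the fructose-derived dioxirane attacks the electron-rich E-trisubstituted alkene through the spiro transition state that gives the (R,R)-oxirane (here 1R,10R), while the Z-alkene flanked by two allylic C–O bonds is deactivated.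

Step 8
Reactants: 9 (2Z,4S)-1-[(tert-butyldimethylsilyl)oxy]-5-[(2R,3R)-3-{2-[(tert-butyldimethylsilyl)oxy]ethyl}-3-methyloxiran-2-yl]-3-methylpent-2-en-4-yl 2-methylpropanoate
Product: 10 (2Z,4S)-1-hydroxy-5-[(2R,3R)-3-(2-hydroxyethyl)-3-methyloxiran-2-yl]-3-methylpent-2-en-4-yl 2-methylpropanoate
Conditions: Bu4NF, AcOH (1:1), THF, 0 °C
Reagents that add atoms: none
Why: Buffered fluoride desilylation cleaves both primary silyl ethers, and the acetic acid suppresses isobutyryl migration and oxirane opening.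

Step 9
Reactants: 10 (2Z,4S)-1-hydroxy-5-[(2R,3R)-3-(2-hydroxyethyl)-3-methyloxiran-2-yl]-3-methylpent-2-en-4-yl 2-methylpropanoate
Product: 11 (2Z,4S)-3-methyl-5-[(2R,3R)-3-methyl-3-(2-oxoethyl)oxiran-2-yl]-1-oxopent-2-en-4-yl 2-methylpropanoate
Conditions: Dess–Martin periodinane, pyridine, CH2Cl2, 0 °C; used at once
Reagents that add atoms: none
Why: Double Dess–Martin oxidation under pyridine buffering gives the Z-enal and the β,γ-epoxy aldehyde without isomerisation or elimination.

Step 10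
Reactants: 12 methyl 2-(bromomethyl)prop-2-enoate
Product: 14 methyl (Z)-3-bromo-2-(bromomethyl)prop-2-enoate, via tribromide 13 (not isolated)
Conditions: Br2, CH2Cl2, 0 °C to rt; then Et3N, 0 °C
Reagents that add atoms: bromine, BrBr
Why: Bromine addition followed by dehydrobromination of a CH2Br arm gives the 3-bromoacrylate, expected mainly as the Z isomer; this geometry is erased in step 11.

Step 11
Reactants: 11 (2Z,4S)-3-methyl-5-[(2R,3R)-3-methyl-3-(2-oxoethyl)oxiran-2-yl]-1-oxopent-2-en-4-yl 2-methylpropanoate; 14 methyl (Z)-3-bromo-2-(bromomethyl)prop-2-enoate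
Product: 17 (1R,3S,6R,7R,8R,10R)-1,10-epoxy-8-hydroxy-3-(2-methylpropanoyloxy)germacra-4Z,11(13)-dien-12,6-olide, via seco bromide silyl ether 15 (not isolated), via lactone silyl ether 16 (not isolated)
Conditions: (i) 14 (1.2 equiv), CrCl2 (10 mol %), L2 (11 mol %), i-Pr2NEt (30 mol %), Mn, Me3SiCl (1.15 equiv), THF, 0 °C; (ii) filter from Mn, dilute to 2 mM, add over 10 h to CrCl2 (6 equiv), THF–DMF, 23 °C; (iii) aq. citric acid, THF, rt
Reagents that add atoms: chlorotrimethylsilane, C[Si](C)(C)Cl (silicon stays only in 15 and 16)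
Why: Proposed new method: the chiral chromium catalyst reduces the primary allylic bromide of 14 to a γ-bromoallylchromium that adds through its γ-carbon to the Si face of the unhindered C8 aldehyde (chair transition state, 8R; the hindered Z-enal is spared), and the alkoxide is released as silyl ether 15, which stops turnover once Me3SiCl is spent; the C7–Br left behind is a second allylic bromide, so excess divalent chromium at high dilution turns 15 into a 2-(methoxycarbonyl)allylchromium that closes the ten-membered ring onto the enal (Zimmerman–Traxler chair, anti adduct, 6R; C7 set by 1,2-induction from C8 with H8 in the alkene plane, the ring chain anti to the incoming aldehyde and the silyloxy group outside), and the C6 chromium alkoxide lactonises onto the ester while O8 is still silylated, which fixes the 12,6-olide; the silyloxy group is too poor a leaving group for 1,4-elimination; closest known chemistry: Takai-type γ-haloallylchromium additions, chromium-catalysed asymmetric 2-(alkoxycarbonyl)allylation of aldehydes, and macrocyclising Nozaki–Hiyama allylation–lactonisation to germacranolides.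

Step 12
Reactants: 18 methyl (Z)-2-methylbut-2-enoate (methyl angelate)
Product: 19 (Z)-2-methylbut-2-en-1-ol
Conditions: i-Bu2AlH, CH2Cl2, −78 °C
Reagents that add atoms: none
Why: 1,2-Hydride reduction of the conjugated ester gives the allylic alcohol without touching the Z geometry.

Step 13
Reactants: 19 (Z)-2-methylbut-2-en-1-ol
Product: 20 [(2S,3R)-2,3-dimethyloxiran-2-yl]methanol
Conditions: Ti(OiPr)4, L-(+)-diisopropyl tartrate, t-BuOOH, 4 Å molecular sieves, CH2Cl2, −20 °C
Reagents that add atoms: tert-butyl hydroperoxide, CC(C)(C)OO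
Why: Sharpless asymmetric epoxidation: with L-(+)-tartrate the oxygen is delivered to the face of the Z-allylic alcohol that gives the (2S,3R)-epoxy alcohol, as with nerol.

Step 14
Reactants: 20 [(2S,3R)-2,3-dimethyloxiran-2-yl]methanol
Product: 21 (2R,3R)-2,3-dimethyloxirane-2-carboxylic acid
Conditions: RuCl3·xH2O (2 mol %), NaIO4, MeCN–EtOAc–H2O, rt
Reagents that add atoms: water, O
Why: Ruthenium tetroxide made in situ oxidises the primary alcohol through the aldehyde hydrate to the acid without opening the oxirane (Sharpless RuCl3/NaIO4 oxidation); C2 becomes 2R only through the change in priorities.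

Step 15
Reactants: 17 (1R,3S,6R,7R,8R,10R)-1,10-epoxy-8-hydroxy-3-(2-methylpropanoyloxy)germacra-4Z,11(13)-dien-12,6-olide; 21 (2R,3R)-2,3-dimethyloxirane-2-carboxylic acid
Product: 23 (1R,3S,6R,7R,8R,10R)-8-[(2R,3R)-2,3-dimethyloxirane-2-carbonyloxy]-1,10-epoxy-3-(2-methylpropanoyloxy)germacra-4Z,11(13)-dien-12,6-olide (CNP0117882.2), via mixed anhydride 22 (not isolated)
Conditions: 2,4,6-trichlorobenzoyl chloride, Et3N, toluene, rt; then 17, DMAP, rt
Reagents that add atoms: 2,4,6-trichlorobenzoyl chloride, O=C(Cl)c1c(Cl)cc(Cl)cc1Cl (stays only in 22)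
Why: Yamaguchi esterification: the mixed anhydride acylates the hindered secondary C8 hydroxyl under DMAP catalysis without touching the stereocentres, the oxiranes or the α-methylene lactone.

## Compound list

1 | but-2-yn-1-ol | CC#CCO | starting material
2 | (Z)-3-iodobut-2-en-1-ol | OC/C=C(/C)I | intermediate
3 | (Z)-tert-butyl[(3-iodobut-2-en-1-yl)oxy]dimethylsilane | CC(C)(C)[Si](C)(C)OC/C=C(/C)I | intermediate
4 | tert-butyl(but-3-yn-1-yloxy)dimethylsilane | C#CCCO[Si](C)(C)C(C)(C)C | starting material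
5 | (E)-6-[(tert-butyldimethylsilyl)oxy]-4-methylhex-3-en-1-ol | OCC/C=C(\C)CCO[Si](C)(C)C(C)(C)C | intermediate
6 | (E)-6-[(tert-butyldimethylsilyl)oxy]-4-methylhex-3-enal | O=CC/C=C(\C)CCO[Si](C)(C)C(C)(C)C | intermediate
7 | (2Z,4S,6E)-1,9-bis[(tert-butyldimethylsilyl)oxy]-3,7-dimethylnona-2,6-dien-4-ol | CC(C)(C)[Si](C)(C)OC/C=C(/C)[C@@H](O)C/C=C(\C)CCO[Si](C)(C)C(C)(C)C | intermediate
8 | (2Z,4S,6E)-1,9-bis[(tert-butyldimethylsilyl)oxy]-3,7-dimethylnona-2,6-dien-4-yl 2-methylpropanoate | CC(C)(C)[Si](C)(C)OC/C=C(/C)[C@@H](OC(=O)C(C)C)C/C=C(\C)CCO[Si](C)(C)C(C)(C)C | intermediate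
9 | (2Z,4S)-1-[(tert-butyldimethylsilyl)oxy]-5-[(2R,3R)-3-{2-[(tert-butyldimethylsilyl)oxy]ethyl}-3-methyloxiran-2-yl]-3-methylpent-2-en-4-yl 2-methylpropanoate | CC(C)(C)[Si](C)(C)OC/C=C(/C)[C@@H](OC(=O)C(C)C)C[C@H]1O[C@]1(C)CCO[Si](C)(C)C(C)(C)C | intermediate
10 | (2Z,4S)-1-hydroxy-5-[(2R,3R)-3-(2-hydroxyethyl)-3-methyloxiran-2-yl]-3-methylpent-2-en-4-yl 2-methylpropanoate | OC/C=C(/C)[C@@H](OC(=O)C(C)C)C[C@H]1O[C@]1(C)CCO | intermediate
11 | (2Z,4S)-3-methyl-5-[(2R,3R)-3-methyl-3-(2-oxoethyl)oxiran-2-yl]-1-oxopent-2-en-4-yl 2-methylpropanoate | O=C/C=C(/C)[C@@H](OC(=O)C(C)C)C[C@H]1O[C@]1(C)CC=O | intermediate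
12 | methyl 2-(bromomethyl)prop-2-enoate | C=C(CBr)C(=O)OC | starting material
13 | methyl 2,3-dibromo-2-(bromomethyl)propanoate | BrCC(Br)(CBr)C(=O)OC | intermediate
14 | methyl (Z)-3-bromo-2-(bromomethyl)prop-2-enoate | BrC/C(C(=O)OC)=C\Br | intermediate
15 | methyl (4R)-3-bromo-2-methylidene-5-[(2R,3R)-2-methyl-3-{(2S,3Z)-3-methyl-2-(2-methylpropanoyloxy)-5-oxopent-3-en-1-yl}oxiran-2-yl]-4-[(trimethylsilyl)oxy]pentanoate (both C3 epimers) | O=C/C=C(/C)[C@@H](OC(=O)C(C)C)C[C@H]1O[C@]1(C)C[C@@H](O[Si](C)(C)C)C(Br)C(=C)C(=O)OC | intermediate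
16 | 8-O-trimethylsilyl ether of 17 | C=C1C(=O)O[C@@H]2/C=C(/C)[C@@H](OC(=O)C(C)C)C[C@H]3O[C@]3(C)C[C@@H](O[Si](C)(C)C)[C@@H]12 | intermediate
17 | (1R,3S,6R,7R,8R,10R)-1,10-epoxy-8-hydroxy-3-(2-methylpropanoyloxy)germacra-4Z,11(13)-dien-12,6-olide | C=C1C(=O)O[C@@H]2/C=C(/C)[C@@H](OC(=O)C(C)C)C[C@H]3O[C@]3(C)C[C@@H](O)[C@@H]12 | intermediate
18 | methyl (Z)-2-methylbut-2-enoate (methyl angelate) | C/C=C(/C)C(=O)OC | starting material
19 | (Z)-2-methylbut-2-en-1-ol | C/C=C(/C)CO | intermediate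
20 | [(2S,3R)-2,3-dimethyloxiran-2-yl]methanol | OC[C@]1(C)O[C@@H]1C | intermediate
21 | (2R,3R)-2,3-dimethyloxirane-2-carboxylic acid | OC(=O)[C@]1(C)O[C@@H]1C | intermediate
22 | (2R,3R)-2,3-dimethyloxirane-2-carboxylic 2,4,6-trichlorobenzoic anhydride | O=C(OC(=O)[C@]1(C)O[C@@H]1C)c1c(Cl)cc(Cl)cc1Cl | intermediate
23 | (1R,3S,6R,7R,8R,10R)-8-[(2R,3R)-2,3-dimethyloxirane-2-carbonyloxy]-1,10-epoxy-3-(2-methylpropanoyloxy)germacra-4Z,11(13)-dien-12,6-olide | C=C1C(=O)O[C@@H]2/C=C(/C)[C@@H](OC(=O)C(C)C)C[C@H]3O[C@]3(C)C[C@@H](OC(=O)[C@]3(C)O[C@@H]3C)[C@@H]12 | target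

## Step count and weak points

Total: 15 steps. Longest linear sequence: 9 steps (4 → 5 → 6 → 7 → 8 → 9 → 10 → 11 → 17 → 23; steps 3 to 9, 11 and 15).

Most likely to fail, first: step 11. The risks are the face selectivity at C8 with a γ-bromo reagent, a premature second reduction that would give oligomers, the C6/C7 outcome of the ring closure, and closure onto a hindered enal. The fallback sets out from 11 and 14 and returns at 16, hence 17. It builds C7–C8 by alkenyl addition and closes the ring by a palladium/indium allylation instead. Bromide 14 and KOAc in DMF give methyl (E)-2-(acetoxymethyl)-3-bromoprop-2-enoate F1. Ni/Cr alkenylation under the conditions of step 5 at the C8 aldehyde of 11 gives methyl (2E,4R)-2-(acetoxymethyl)-4-hydroxy-5-[(2R,3R)-2-methyl-3-{(2S,3Z)-3-methyl-2-(2-methylpropanoyloxy)-5-oxopent-3-en-1-yl}oxiran-2-yl]pent-2-enoate F2. Me3SiCl and imidazole give its 4-O-trimethylsilyl ether F3. Pd(PPh3)4 and InI in THF at 2 mM convert the allylic acetate into an allylindium that adds to the enal and lactonises to 16, and citric acid gives 17.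

Second: step 5. The risks are the enantioselectivity and the sense of induction with the Z-trisubstituted iodide. The fallback sets out from 6 and 3 and returns at 7; the stereocentre then comes from a ketone reduction, not from the C–C bond formation. Coupling without ligand (CrCl2, NiCl2 cat., DMSO) gives racemic (2Z,6E)-1,9-bis[(tert-butyldimethylsilyl)oxy]-3,7-dimethylnona-2,6-dien-4-ol F4. Dess–Martin oxidation gives (2Z,6E)-1,9-bis[(tert-butyldimethylsilyl)oxy]-3,7-dimethylnona-2,6-dien-4-one F5. (R)-2-Methyl-CBS-oxazaborolidine with BH3·SMe2 at −30 °C, the alkenyl group acting as the large substituent, gives 7.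

Third: step 7. The risks are the site and face selectivity of the early epoxidation, and the survival of the oxirane and of the β,γ-epoxy aldehyde through steps 9 and 11. The fallback sets out from 8 and returns at 23; the alkene is carried through and epoxidised last. Bu4NF/AcOH gives (2Z,4S,6E)-1,9-dihydroxy-3,7-dimethylnona-2,6-dien-4-yl 2-methylpropanoate F6. Dess–Martin oxidation gives (2Z,4S,6E)-3,7-dimethyl-1,9-dioxonona-2,6-dien-4-yl 2-methylpropanoate F7. The conditions of step 11 with 14 lead through methyl (4R,6E,9S,10Z)-3-bromo-6,10-dimethyl-2-methylidene-9-(2-methylpropanoyloxy)-12-oxo-4-[(trimethylsilyl)oxy]dodeca-6,10-dienoate F8 and the 8-O-trimethylsilyl ether of the macrocycle F9 to (3S,6R,7R,8R)-8-hydroxy-3-(2-methylpropanoyloxy)germacra-1(10)E,4Z,11(13)-trien-12,6-olide F10. Yamaguchi esterification with 21 through 22 gives (3S,6R,7R,8R)-8-[(2R,3R)-2,3-dimethyloxirane-2-carbonyloxy]-3-(2-methylpropanoyloxy)germacra-1(10)E,4Z,11(13)-trien-12,6-olide F11. The 1(10)-alkene is then the only electron-rich alkene left and is epoxidised with the Shi ketone and KHSO5, where reagent control and peripheral attack on the ring alkene are expected to reinforce each other, giving 23.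

## Further compounds

F1 | step 11 | methyl (E)-2-(acetoxymethyl)-3-bromoprop-2-enoate | CC(=O)OC/C(C(=O)OC)=C\Br
F2 | step 11 | methyl (2E,4R)-2-(acetoxymethyl)-4-hydroxy-5-[(2R,3R)-2-methyl-3-{(2S,3Z)-3-methyl-2-(2-methylpropanoyloxy)-5-oxopent-3-en-1-yl}oxiran-2-yl]pent-2-enoate | O=C/C=C(/C)[C@@H](OC(=O)C(C)C)C[C@H]1O[C@]1(C)C[C@@H](O)/C=C(\COC(C)=O)C(=O)OC
F3 | step 11 | 4-O-trimethylsilyl ether of F2 | O=C/C=C(/C)[C@@H](OC(=O)C(C)C)C[C@H]1O[C@]1(C)C[C@@H](O[Si](C)(C)C)/C=C(\COC(C)=O)C(=O)OC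
F4 | step 5 | (2Z,6E)-1,9-bis[(tert-butyldimethylsilyl)oxy]-3,7-dimethylnona-2,6-dien-4-ol (racemic) | CC(C)(C)[Si](C)(C)OC/C=C(/C)C(O)C/C=C(\C)CCO[Si](C)(C)C(C)(C)C
F5 | step 5 | (2Z,6E)-1,9-bis[(tert-butyldimethylsilyl)oxy]-3,7-dimethylnona-2,6-dien-4-one | CC(C)(C)[Si](C)(C)OC/C=C(/C)C(=O)C/C=C(\C)CCO[Si](C)(C)C(C)(C)C
F6 | step 7 | (2Z,4S,6E)-1,9-dihydroxy-3,7-dimethylnona-2,6-dien-4-yl 2-methylpropanoate | OC/C=C(/C)[C@@H](OC(=O)C(C)C)C/C=C(\C)CCO
F7 | step 7 | (2Z,4S,6E)-3,7-dimethyl-1,9-dioxonona-2,6-dien-4-yl 2-methylpropanoate | O=C/C=C(/C)[C@@H](OC(=O)C(C)C)C/C=C(\C)CC=O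
F8 | step 7 | methyl (4R,6E,9S,10Z)-3-bromo-6,10-dimethyl-2-methylidene-9-(2-methylpropanoyloxy)-12-oxo-4-[(trimethylsilyl)oxy]dodeca-6,10-dienoate (both C3 epimers) | O=C/C=C(/C)[C@@H](OC(=O)C(C)C)C/C=C(\C)C[C@@H](O[Si](C)(C)C)C(Br)C(=C)C(=O)OC
F9 | step 7 | 8-O-trimethylsilyl ether of F10 | C=C1C(=O)O[C@@H]2/C=C(/C)[C@@H](OC(=O)C(C)C)C/C=C(\C)C[C@@H](O[Si](C)(C)C)[C@@H]12
F10 | step 7 | (3S,6R,7R,8R)-8-hydroxy-3-(2-methylpropanoyloxy)germacra-1(10)E,4Z,11(13)-trien-12,6-olide | C=C1C(=O)O[C@@H]2/C=C(/C)[C@@H](OC(=O)C(C)C)C/C=C(\C)C[C@@H](O)[C@@H]12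
F11 | step 7 | (3S,6R,7R,8R)-8-[(2R,3R)-2,3-dimethyloxirane-2-carbonyloxy]-3-(2-methylpropanoyloxy)germacra-1(10)E,4Z,11(13)-trien-12,6-olide | C=C1C(=O)O[C@@H]2/C=C(/C)[C@@H](OC(=O)C(C)C)C/C=C(\C)C[C@@H](OC(=O)[C@]3(C)O[C@@H]3C)[C@@H]12
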